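**Plan**
- Retrosynthesis: the 7‑O–Si bond is cut last. Ring B is then cut at C1'–C2', C2'–C3' and C4'–C5', which leads back to dienyl diazo ketone 14 and prenylated ynol ether 18.
- 14 is cut at its diazo group and its C=C bond to chroman‑3‑carbaldehyde 10; ring C is cut at O1–C2 and C3–C4 to a salicylaldehyde and acrylonitrile; 18 is cut at its propargylic C–C bond.
- Forward: ring A is bought and formylated, ring C is annulated onto it, the four‑carbon diazo enone arm is grown from C3, and ring B is built last by benzannulation, followed by desilylation.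
- Stereochemistry: the only stereocentre, C3, is set by asymmetric hydrogenation of chromene acid 6 with Ru(OAc)2[(R)-BINAP]. The S acid, ester and aldehyde have the spatial arrangement of the R target (the descriptor changes by CIP priority only), and every later step is run so as not to enolise this centre.
- The 7‑OH travels as a MOM ether through the basic steps and as a TBS ether through the key step.

Key step: step 12

Remark: the ligand antipode in step 5 is assigned by analogy with tiglic‑type α‑substituted acrylic acids; the first run would confirm which antipode gives the S acid, and both are available.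

**Step 1**
Reactants: 1 5-methoxyresorcinol
Product: 2 2,4-dihydroxy-6-methoxybenzaldehyde
Conditions: POCl3, DMF, MeCN, 0 °C → rt; then H2O, 50 °C
Reagents that add atoms: N,N-dimethylformamide CN(C)C=O; water O
Why: Vilsmeier–Haack formylation should go para to one hydroxyl and ortho to the other (as with resorcinol and orcinol) rather than between the two hydroxyls, and the iminium salt is hydrolysed on work-up.

**Step 2**
Reactants: 2 2,4-dihydroxy-6-methoxybenzaldehyde
Product: 3 2-hydroxy-6-methoxy-4-(methoxymethoxy)benzaldehyde
Conditions: MOMCl (1.05 equiv), K2CO3, acetone, 0 °C → rt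
Reagents that add atoms: chloromethyl methyl ether COCCl
Why: Williamson-type O-alkylation should be selective for the 4-OH, which is the more acidic and is not held in the hydrogen bond to the aldehyde that deactivates the 2-OH.

**Step 3**
Reactants: 3 2-hydroxy-6-methoxy-4-(methoxymethoxy)benzaldehyde; 4 acrylonitrile
Product: 5 5-methoxy-7-(methoxymethoxy)-2H-chromene-3-carbonitrile
Conditions: DABCO (0.5 equiv), acrylonitrile (neat), reflux
Reagents that add atoms: none
Why: The DABCO-mediated oxa-Michael addition and intramolecular aldol condensation of a salicylaldehyde (Baylis–Hillman-type chromene annulation) closes ring C, and acrylonitrile is chosen because it cannot divert to a coumarin as acrylate esters can.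

**Step 4**
Reactants: 5 5-methoxy-7-(methoxymethoxy)-2H-chromene-3-carbonitrile
Product: 6 5-methoxy-7-(methoxymethoxy)-2H-chromene-3-carboxylic acid
Conditions: NaOH (10% aq), EtOH, reflux; then H3PO4 to pH 3, 0 °C
Reagents that add atoms: water O; sodium hydroxide [Na+].[OH-]
Why: Alkaline nitrile hydrolysis leaves the base-stable MOM ether and the chromene untouched, and cold phosphate acidification should free the acid without cleaving the acetal.

**Step 5**
Reactants: 6 5-methoxy-7-(methoxymethoxy)-2H-chromene-3-carboxylic acid
Product: 7 (S)-5-methoxy-7-(methoxymethoxy)chroman-3-carboxylic acid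
Conditions: Ru(OAc)2[(R)-BINAP] (1 mol %), H2 (4 bar), MeOH, 40 °C
Reagents that add atoms: none
Why: Carboxylate-directed asymmetric hydrogenation of a trisubstituted α,β-unsaturated acid, in which the carboxylate binds ruthenium and the BINAP pocket selects the alkene face, should deliver hydrogen to C3 to give the S acid, which has the spatial arrangement of the R target.

**Step 6**
Reactants: 7 (S)-5-methoxy-7-(methoxymethoxy)chroman-3-carboxylic acid
Product: 8 methyl (S)-7-hydroxy-5-methoxychroman-3-carboxylate
Conditions: HCl (1.25 M in MeOH), 50 °C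
Reagents that add atoms: methanol CO
Why: Acid-catalysed acetal methanolysis (MOM cleavage) and Fischer esterification run in the same medium, excess methanol traps the methoxymethyl cation, and C3 is not enolised under these conditions.

**Step 7**
Reactants: 8 methyl (S)-7-hydroxy-5-methoxychroman-3-carboxylate
Product: 9 methyl (S)-7-(tert-butyldimethylsilyloxy)-5-methoxychroman-3-carboxylate
Conditions: TBSCl, imidazole, DMF, rt
Reagents that add atoms: tert-butyldimethylsilyl chloride CC(C)(C)[Si](C)(C)Cl
Why: Imidazole-promoted silylation of the only free hydroxyl gives an aryl silyl ether that withstands hydride, ylide, amide base at −78 °C and light, and is later removed by fluoride.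

**Step 8**
Reactants: 9 methyl (S)-7-(tert-butyldimethylsilyloxy)-5-methoxychroman-3-carboxylate
Product: 10 (S)-7-(tert-butyldimethylsilyloxy)-5-methoxychroman-3-carbaldehyde
Conditions: i-Bu2AlH (1.1 equiv), CH2Cl2, −78 °C; MeOH, then aq potassium sodium tartrate
Reagents that add atoms: none
Why: Partial reduction of the ester stops at the tetrahedral aluminium hemiacetal at −78 °C, and the neutral tartrate work-up with immediate use of the crude aldehyde should keep the α-stereocentre intact.

**Step 9**
Reactants: 10 (S)-7-(tert-butyldimethylsilyloxy)-5-methoxychroman-3-carbaldehyde; 11 1-(triphenylphosphoranylidene)propan-2-one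
Product: 12 (R,E)-4-[7-(tert-butyldimethylsilyloxy)-5-methoxychroman-3-yl]but-3-en-2-one
Conditions: 11 (1.5 equiv), CH2Cl2, rt → 40 °C
Reagents that add atoms: none
Why: Wittig olefination with a stabilised keto ylide should give the E enone and, being only weakly basic, should not enolise the α-branched aldehyde.

**Step 10**
Reactants: 12 (R,E)-4-[7-(tert-butyldimethylsilyloxy)-5-methoxychroman-3-yl]but-3-en-2-one
Product: 14 (R,E)-4-[7-(tert-butyldimethylsilyloxy)-5-methoxychroman-3-yl]-1-diazobut-3-en-2-one, via trifluoroacetyl diketone 13 (not isolated)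
Conditions: LiN(SiMe3)2, THF, −78 °C; CF3CO2CH2CF3, −78 °C; aq HCl wash; then MsN3, Et3N, H2O (1 equiv), MeCN, rt
Reagents that add atoms: methanesulfonyl azide CS(=O)(=O)N=[N+]=[N-]
Why: Detrifluoroacetylative diazo transfer (Regitz-type transfer to an activated ketone) relies on kinetic deprotonation of the methyl group rather than the γ C3–H at −78 °C, Claisen trifluoroacetylation, and azide transfer under triethylamine with loss of the trifluoroacetyl group, so the E alkene and C3 should stay untouched.

**Step 11**
Reactants: 15 chloroacetaldehyde dimethyl acetal; 16 prenyl bromide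
Product: 18 1-methoxy-5-methylhex-4-en-1-yne, via sodium methoxyacetylide 17 (not isolated)
Conditions: NaNH2 (3 equiv), liquid NH3, −33 °C; then 16, −33 °C; NH4Cl
Reagents that add atoms: none
Why: Double elimination of HCl and methanol from the chloroacetal gives the alkoxyacetylide, whose SN2 alkylation at the primary carbon of the allylic bromide is the classical route to 1-alkoxyalk-1-ynes, and no amide base is left over to isomerise the skipped enyne.

**Step 12**
Reactants: 14 (R,E)-4-[7-(tert-butyldimethylsilyloxy)-5-methoxychroman-3-yl]-1-diazobut-3-en-2-one; 18 1-methoxy-5-methylhex-4-en-1-yne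
Product: 23 6-[(R)-7-(tert-butyldimethylsilyloxy)-5-methoxychroman-3-yl]-3-methoxy-2-(3-methylbut-2-en-1-yl)phenol, via vinylketene 19 (not isolated), via cyclobutenone 20 (not isolated), via dienylketene 21 (not isolated), via cyclohexadienone 22 (not isolated)
Conditions: hν (300 nm), 18 (2 equiv), degassed ClCH2CH2Cl, rt; then 80 °C
Reagents that add atoms: none
Why: Light expels N2 from 14 and the alkenyl group migrates (photochemical Wolff rearrangement) to give vinylketene 19, whose ketene C=C adds ynol ether 18 in a [2+2] cycloaddition to 4-alkenylcyclobutenone 20, and conrotatory 4π opening then gives dienylketene 21. Ring B closes by a thermal disrotatory 6π electrocyclisation of 21, the ketene carbon bonding to the alkene terminus attached to chroman C3, and cyclohexadienone 22 tautomerises to the phenol. The closest known reaction type is the Danheiser benzannulation in its diazo ketone variant with alkoxy- and siloxyalkynes. No stereocentre is created, since the sp3 centres of 20 and 22 vanish on aromatisation and C3 is a spectator in a neutral, base-free sequence. The regiochemistry needed (prenyl at C3' beside the new hydroxyl, methoxy at C4') follows from the polarity of the ynol ether, whose nucleophilic prenyl-bearing carbon attacks the electrophilic ketene carbon, so that C2'–C3', C4'–C5' and C1'–C2' form without a regioisomer. The E geometry of 14 holds the C3–H away from the ketene so that no 1,5-hydrogen shift competes, and the excess of 18 should outrun capture of 19 by the phenolic product.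

**Step 13**
Reactants: 23 6-[(R)-7-(tert-butyldimethylsilyloxy)-5-methoxychroman-3-yl]-3-methoxy-2-(3-methylbut-2-en-1-yl)phenol
Product: 24 (R)-3-[2-hydroxy-4-methoxy-3-(3-methylbut-2-en-1-yl)phenyl]-5-methoxychroman-7-ol
Conditions: Bu4NF, AcOH, THF, 0 °C
Reagents that add atoms: none
Why: Fluoride-induced cleavage of the aryl silyl ether, buffered with acetic acid so that the electron-rich phenoxides are not exposed to air as free anions, should leave the prenyl group, the methyl ethers and C3 untouched.

**Compound list**
1 | 5-methoxyresorcinol | COc1cc(O)cc(O)c1 | starting material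
2 | 2,4-dihydroxy-6-methoxybenzaldehyde | COc1cc(O)cc(O)c1C=O | intermediate
3 | 2-hydroxy-6-methoxy-4-(methoxymethoxy)benzaldehyde | COCOc1cc(O)c(C=O)c(OC)c1 | intermediate
4 | acrylonitrile | C=CC#N | starting material
5 | 5-methoxy-7-(methoxymethoxy)-2H-chromene-3-carbonitrile | COCOc1cc(OC)c2C=C(C#N)COc2c1 | intermediate
6 | 5-methoxy-7-(methoxymethoxy)-2H-chromene-3-carboxylic acid | COCOc1cc(OC)c2C=C(C(=O)O)COc2c1 | intermediate
7 | (S)-5-methoxy-7-(methoxymethoxy)chroman-3-carboxylic acid | COc1cc(OCOC)cc2c1C[C@H](C(=O)O)CO2 | intermediate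
8 | methyl (S)-7-hydroxy-5-methoxychroman-3-carboxylate | COc1cc(O)cc2c1C[C@H](C(=O)OC)CO2 | intermediate
9 | methyl (S)-7-(tert-butyldimethylsilyloxy)-5-methoxychroman-3-carboxylate | COc1cc(O[Si](C)(C)C(C)(C)C)cc2c1C[C@H](C(=O)OC)CO2 | intermediate
10 | (S)-7-(tert-butyldimethylsilyloxy)-5-methoxychroman-3-carbaldehyde | COc1cc(O[Si](C)(C)C(C)(C)C)cc2c1C[C@H](C=O)CO2 | intermediate
11 | 1-(triphenylphosphoranylidene)propan-2-one | CC(=O)C=P(c1ccccc1)(c1ccccc1)c1ccccc1 | starting material
12 | (R,E)-4-[7-(tert-butyldimethylsilyloxy)-5-methoxychroman-3-yl]but-3-en-2-one | COc1cc(O[Si](C)(C)C(C)(C)C)cc2c1C[C@H](/C=C/C(C)=O)CO2 | intermediate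
13 | (R,E)-6-[7-(tert-butyldimethylsilyloxy)-5-methoxychroman-3-yl]-1,1,1-trifluorohex-5-ene-2,4-dione | COc1cc(O[Si](C)(C)C(C)(C)C)cc2c1C[C@H](/C=C/C(=O)CC(=O)C(F)(F)F)CO2 | intermediate
14 | (R,E)-4-[7-(tert-butyldimethylsilyloxy)-5-methoxychroman-3-yl]-1-diazobut-3-en-2-one | COc1cc(O[Si](C)(C)C(C)(C)C)cc2c1C[C@H](/C=C/C(=O)C=[N+]=[N-])CO2 | intermediate
15 | chloroacetaldehyde dimethyl acetal | COC(CCl)OC | starting material
16 | prenyl bromide (1-bromo-3-methylbut-2-ene) | CC(C)=CCBr | starting material
17 | sodium methoxyacetylide | COC#[C-].[Na+] | intermediate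
18 | 1-methoxy-5-methylhex-4-en-1-yne | COC#CCC=C(C)C | intermediate
19 | (R,E)-4-[7-(tert-butyldimethylsilyloxy)-5-methoxychroman-3-yl]buta-1,3-dien-1-one | COc1cc(O[Si](C)(C)C(C)(C)C)cc2c1C[C@H](/C=C/C=C=O)CO2 | intermediate
20 | 4-{(E)-2-[(R)-7-(tert-butyldimethylsilyloxy)-5-methoxychroman-3-yl]ethenyl}-3-methoxy-2-(3-methylbut-2-en-1-yl)cyclobut-2-en-1-one (C4 epimers) | COc1cc(O[Si](C)(C)C(C)(C)C)cc2c1C[C@H](/C=C/C1C(=O)C(CC=C(C)C)=C1OC)CO2 | intermediate
21 | (3E,5E)-6-[(R)-7-(tert-butyldimethylsilyloxy)-5-methoxychroman-3-yl]-3-methoxy-2-(3-methylbut-2-en-1-yl)hexa-1,3,5-trien-1-one | COc1cc(O[Si](C)(C)C(C)(C)C)cc2c1C[C@H](/C=C/C=C(/OC)C(CC=C(C)C)=C=O)CO2 | intermediate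
22 | 6-[(R)-7-(tert-butyldimethylsilyloxy)-5-methoxychroman-3-yl]-3-methoxy-2-(3-methylbut-2-en-1-yl)cyclohexa-2,4-dien-1-one (C6 epimers) | COc1cc(O[Si](C)(C)C(C)(C)C)cc2c1C[C@H](C1C=CC(OC)=C(CC=C(C)C)C1=O)CO2 | intermediate
23 | 6-[(R)-7-(tert-butyldimethylsilyloxy)-5-methoxychroman-3-yl]-3-methoxy-2-(3-methylbut-2-en-1-yl)phenol (7-O-TBS isoflavan) | COc1cc(O[Si](C)(C)C(C)(C)C)cc2c1C[C@H](c1ccc(OC)c(CC=C(C)C)c1O)CO2 | intermediate
24 | (R)-3-[2-hydroxy-4-methoxy-3-(3-methylbut-2-en-1-yl)phenyl]-5-methoxychroman-7-ol | COc1cc(O)cc2c1C[C@H](c1ccc(OC)c(CC=C(C)C)c1O)CO2 | target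

**Step count**
Total: 13 steps. Longest linear sequence: 12 steps (steps 1–10, 12, 13); step 11 is the side branch.

**Steps most likely to fail**

1. Step 12. The photolysis may go astray in three ways: the electron-rich arenes may screen the diazo ketone, the ynol ether may be degraded under irradiation, or the vinylketene may be captured by the phenolic product before it meets the alkyne.
The fallback sets out from 14 and separates ketene formation from the light. Rearrangement of 14 in the dark with PhCO2Ag and Et3N in THF–H2O (Arndt–Eistert conditions) should give (R,E)-4-[7-(tert-butyldimethylsilyloxy)-5-methoxychroman-3-yl]but-3-enoic acid F1. (COCl)2 with catalytic DMF in CH2Cl2 would convert it to (R,E)-4-[7-(tert-butyldimethylsilyloxy)-5-methoxychroman-3-yl]but-3-enoyl chloride F2. Slow addition of F2 to Et3N and excess 18 in toluene at rt generates vinylketene 19 by dehydrochlorination, with the E alkene retained. Thermal [2+2] addition to 20 and heating to 80 °C then return the route to 23.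

2. Step 9. Configurational purity at C3 may be lost: the keto ylide reacts slowly, and over that time the α-branched β-aryloxy aldehyde can enolise, or open by retro-oxa-Michael reaction and reclose.
The fallback sets out from 10 and replaces the olefination by a fast carbonyl addition at low temperature. The lithium enolate of acetone (LiN(i-Pr)2, acetone, THF, −78 °C) should add within minutes to give 4-[(S)-7-(tert-butyldimethylsilyloxy)-5-methoxychroman-3-yl]-4-hydroxybutan-2-one F3 as carbinol epimers, which is of no consequence. MsCl and Et3N in CH2Cl2 at 0 °C give 4-[(S)-7-(tert-butyldimethylsilyloxy)-5-methoxychroman-3-yl]-4-(methylsulfonyloxy)butan-2-one F4. F4 eliminates in the same flask by an E1cB path to the E enone, and the route is rejoined at 12.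

3. Step 5. Facial selectivity may be insufficient on this cyclic trisubstituted acid, for instance if the ring oxygen competes for ruthenium, or the sense of induction may be opposite to the one assigned.
The fallback sets out from 6 and replaces catalyst control by separation of covalent diastereomers. H2 over Pd/C in EtOAc gives rac-5-methoxy-7-(methoxymethoxy)chroman-3-carboxylic acid F5. Coupling with (S)-4-benzyloxazolidin-2-one (DCC, catalytic DMAP, CH2Cl2) gives two imides, separable by chromatography: (S)-4-benzyl-3-[(S)-5-methoxy-7-(methoxymethoxy)chroman-3-carbonyl]oxazolidin-2-one F6 and (S)-4-benzyl-3-[(R)-5-methoxy-7-(methoxymethoxy)chroman-3-carbonyl]oxazolidin-2-one F7. The configuration of each would be assigned by correlation or crystallography. LiOH and H2O2 in THF–H2O at 0 °C cleave F6 without epimerisation, and the route is rejoined at 7.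

**Further compounds**
F1 | step 12 | (R,E)-4-[7-(tert-butyldimethylsilyloxy)-5-methoxychroman-3-yl]but-3-enoic acid | COc1cc(O[Si](C)(C)C(C)(C)C)cc2c1C[C@H](/C=C/CC(=O)O)CO2
F2 | step 12 | (R,E)-4-[7-(tert-butyldimethylsilyloxy)-5-methoxychroman-3-yl]but-3-enoyl chloride | COc1cc(O[Si](C)(C)C(C)(C)C)cc2c1C[C@H](/C=C/CC(=O)Cl)CO2
F3 | step 9 | 4-[(S)-7-(tert-butyldimethylsilyloxy)-5-methoxychroman-3-yl]-4-hydroxybutan-2-one (carbinol epimers) | COc1cc(O[Si](C)(C)C(C)(C)C)cc2c1C[C@H](C(O)CC(C)=O)CO2
F4 | step 9 | 4-[(S)-7-(tert-butyldimethylsilyloxy)-5-methoxychroman-3-yl]-4-(methylsulfonyloxy)butan-2-one (epimers at the sulfonate carbon) | COc1cc(O[Si](C)(C)C(C)(C)C)cc2c1C[C@H](C(OS(C)(=O)=O)CC(C)=O)CO2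
F5 | step 5 | rac-5-methoxy-7-(methoxymethoxy)chroman-3-carboxylic acid | COc1cc(OCOC)cc2c1CC(C(=O)O)CO2
F6 | step 5 | (S)-4-benzyl-3-[(S)-5-methoxy-7-(methoxymethoxy)chroman-3-carbonyl]oxazolidin-2-one | COc1cc(OCOC)cc2c1C[C@H](C(=O)N1[C@@H](Cc3ccccc3)COC1=O)CO2
F7 | step 5 | (S)-4-benzyl-3-[(R)-5-methoxy-7-(methoxymethoxy)chroman-3-carbonyl]oxazolidin-2-one | COc1cc(OCOC)cc2c1C[C@@H](C(=O)N1[C@@H](Cc3ccccc3)COC1=O)CO2
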